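**Plan**
- Retrosynthesis: the exocyclic C–I bond is traced back to a 5-(diiodomethylidene) lactone and then to a 5-methylidene group, and C4–Br to C4–O-t-Bu. The lactone bond O1–C2 is cut next, and last the C3–C1' and C5–CH2 bonds.
- Enabling feature: in the furanone ring (O1, C2, C3, C4, C5) the chain C2–C3=C4–C5 is held cis by the ring double bond and C5 is an enol-ester carbon. Taking O1 off C2 and joining C2 to C5 gives a cyclobut-2-enone with OH on the former C5, a pattern that a squarate ester supplies.
- Forward: the side-chain organolithium adds to di-tert-butyl squarate (C3–C1') and the adduct is rearranged to a cyclobutenedione. Me3SiCH2Li adds to its ketone carbonyl (C5–CH2), and Pb(OAc)4 then turns the four-membered ring into the only ring of the target.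
- The carbinol carbon carries CH2SiMe3 rather than CH3, so that the cation formed on ring closure sheds silicon and gives the exocyclic alkene directly.
- Finish: O-t-Bu to Br, two iodination–dehydrochlorination cycles, MOM removal, then Pd-catalysed removal of the iodine on the O1 side.
- Stereochemistry: C1' (R) is set by (R)-BINAL-H reduction of butanoyltributylstannane and carried with retention through Sn–Li exchange and carbonyl addition. The (5E)-iodoalkene (iodine on the C4 side) comes from site-selective hydrogenolysis of the diiodide.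

Key step: step 6

Assumption: di-tert-butyl squarate, (trimethylsilyl)methyllithium solution and bromodimethylborane are taken as purchasable; the C4 epimers of 13 and the E/Z isomers of 18 are carried on as mixtures because both elements are erased later.

**Step 1**
Reactants: 1 tributyltin hydride; 2 butanal
Product: 5 1-(tributylstannyl)butan-1-one, via tributylstannyllithium 3 (not isolated), via lithium stannyl alkoxide 4 (not isolated)
Conditions: LDA, THF, 0 °C; 2, −78 °C; 1,1'-(azodicarbonyl)dipiperidine (ADD), −78 → 0 °C
Reagents that add atoms: none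
Why: Stannyl anion 1,2-addition to the aldehyde followed by Oppenauer-type hydride transfer from the alkoxide to the azodicarboxamide is the standard one-flask entry to acylstannanes, and no stereocentre is kept.

**Step 2**
Reactants: 5 1-(tributylstannyl)butan-1-one
Product: 6 (1S)-1-(tributylstannyl)butan-1-ol
Conditions: (R)-BINAL-H (3 equiv), THF, −78 °C
Reagents that add atoms: none
Why: Enantioface-selective BINAL-H reduction of an acylstannane, in which the stannyl group takes the place that an unsaturated substituent occupies in the six-membered hydride-transfer transition state, so the (R)-reagent should give the (S)-carbinol that sets C1'; the labile product is used at once.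

**Step 3**
Reactants: 6 (1S)-1-(tributylstannyl)butan-1-ol
Product: 7 tributyl[(1S)-1-(methoxymethoxy)butyl]stannane
Conditions: MOMCl, i-Pr2NEt, CH2Cl2, 0 °C → rt
Reagents that add atoms: chloromethyl methyl ether, COCCl
Why: O-Alkylation to the methoxymethyl acetal under amine base leaves the C–Sn stereocentre untouched and gives the stable, chelating α-alkoxystannane.

**Step 4**
Reactants: 7 tributyl[(1S)-1-(methoxymethoxy)butyl]stannane; 8 di-tert-butyl squarate
Product: 11 3-tert-butoxy-4-[(1R)-1-(methoxymethoxy)butyl]cyclobut-3-ene-1,2-dione, via α-alkoxyalkyllithium 9 (not isolated), via lithium alkoxide adduct 10 (not isolated)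
Conditions: n-BuLi (1.0 equiv), THF, −78 °C; 8, −78 °C; (CF3CO)2O, −78 → 0 °C; aq. NaHCO3
Reagents that add atoms: none
Why: Tin–lithium exchange and 1,2-addition of the configurationally stable, internally chelated α-alkoxy organolithium should both go with retention at −78 °C, and O-trifluoroacetylation of the adduct triggers the usual squarate-adduct rearrangement (ionisation, loss of one tert-butyl group) to the 3-alkoxy-4-alkylcyclobutenedione.

**Step 5**
Reactants: 11 3-tert-butoxy-4-[(1R)-1-(methoxymethoxy)butyl]cyclobut-3-ene-1,2-dione; 12 (trimethylsilyl)methyllithium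
Product: 13 3-tert-butoxy-4-hydroxy-2-[(1R)-1-(methoxymethoxy)butyl]-4-[(trimethylsilyl)methyl]cyclobut-2-en-1-one (both C4 epimers)
Conditions: THF, −78 °C; AcOH, −78 °C
Reagents that add atoms: none
Why: Organolithium 1,2-addition goes to the ketone-like carbonyl next to the alkoxy-bearing carbon, not to the vinylogous ester carbonyl; the new carbinol centre forms without control and is erased in step 6, and a lithium β-silyl alkoxide should not undergo Peterson elimination at this temperature.

**Step 6**
Reactants: 13 3-tert-butoxy-4-hydroxy-2-[(1R)-1-(methoxymethoxy)butyl]-4-[(trimethylsilyl)methyl]cyclobut-2-en-1-one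
Product: 14 4-tert-butoxy-3-[(1R)-1-(methoxymethoxy)butyl]-5-methylidenefuran-2(5H)-one
Conditions: Pb(OAc)4 (1.3 equiv), PhMe, rt
Reagents that add atoms: none
Why: Ligand exchange gives a lead(IV) alkoxide that breaks down to an alkoxy radical (or its polar equivalent), and β-scission of the strained ring bond between the carbinol carbon and the carbonyl carbon leaves an acyl radical held cis to the new α-silyl ketone across the former cyclobutene double bond; oxidation to the acylium ion and attack by the ketone oxygen then forms the O1–C2 bond. This is the known lead tetraacetate ring expansion of 4-hydroxycyclobut-2-enones to 2(5H)-furanones, ended here by a Peterson-type β-silyl elimination instead of acetate capture. The lactone closes in a 5-exo-dig sense at the acylium carbon (its C≡O+ stays outside the ring), which the cis-locked C2–C3=C4–C5 chain makes unavoidable. The C5 oxocarbenium ion is β to silicon, so acetate removes Me3Si and the exocyclic C5=CH2 bond appears regiospecifically; any 5-acetoxy-5-(silylmethyl) lactone formed by capture should collapse to the same alkene by loss of Me3SiOAc. No stereocentre is created, and C1' is remote from every bond that changes. The step needs cleavage of the ring bond to the carbonyl carbon rather than to the vinylic carbon or to CH2SiMe3, which strain release and the stability of an acyl radical over a vinyl or primary alkyl radical should secure.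

**Step 7**
Reactants: 14 4-tert-butoxy-3-[(1R)-1-(methoxymethoxy)butyl]-5-methylidenefuran-2(5H)-one
Product: 16 4-bromo-3-[(1R)-1-(methoxymethoxy)butyl]-5-methylidenefuran-2(5H)-one, via tetronic acid 15 (not isolated)
Conditions: TFA, CH2Cl2, 0 °C, brief, evaporate; (COBr)2, DMF (cat.), CH2Cl2, 0 °C → rt
Reagents that add atoms: oxalyl bromide, O=C(Br)C(=O)Br
Why: Acidolysis of the tert-butyl enol ether (E1 loss of isobutene, faster than MOM cleavage at 0 °C) uncovers the vinylogous acid, which the Vilsmeier-type bromoiminium salt converts into the vinylogous acyl bromide by O-activation and addition–elimination of bromide at C4.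

**Step 8**
Reactants: 16 4-bromo-3-[(1R)-1-(methoxymethoxy)butyl]-5-methylidenefuran-2(5H)-one
Product: 18 4-bromo-5-(iodomethylidene)-3-[(1R)-1-(methoxymethoxy)butyl]furan-2(5H)-one (5E/5Z mixture), via chloro iodide 17 (not isolated)
Conditions: ICl (1.1 equiv), CH2Cl2, −78 → 0 °C; i-Pr2NEt, 0 °C → rt
Reagents that add atoms: iodine monochloride, ClI
Why: Halogen addition–dehydrohalogenation at the exocyclic enol-ester double bond, the standard route to 5-(halomethylidene)furanones, puts I+ on the terminal carbon and chloride on the oxocarbenium carbon C5, and the amine then removes HCl; either alkene geometry is acceptable.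

**Step 9**
Reactants: 18 4-bromo-5-(iodomethylidene)-3-[(1R)-1-(methoxymethoxy)butyl]furan-2(5H)-one
Product: 20 4-bromo-5-(diiodomethylidene)-3-[(1R)-1-(methoxymethoxy)butyl]furan-2(5H)-one, via chloro diiodide 19 (not isolated)
Conditions: ICl (1.5 equiv), CH2Cl2, 0 °C → rt; i-Pr2NEt, 0 °C → rt
Reagents that add atoms: iodine monochloride, ClI
Why: A second halogen addition–dehydrohalogenation cycle of the same type, with I+ again going to the carbon remote from O1, converts both isomers of 18 into one diiodide and so removes the geometry question of step 8.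

**Step 10**
Reactants: 20 4-bromo-5-(diiodomethylidene)-3-[(1R)-1-(methoxymethoxy)butyl]furan-2(5H)-one
Product: 22 4-bromo-5-(diiodomethylidene)-3-[(1R)-1-hydroxybutyl]furan-2(5H)-one, via bromomethyl ether 21 (not isolated)
Conditions: Me2BBr, CH2Cl2, −78 °C; aq. NaHCO3
Reagents that add atoms: none
Why: Bromoborane cleavage of a methoxymethyl ether takes place at the acetal carbon at −78 °C, so the C1'–O bond and its configuration stay intact, and the lactone, C4–Br and the diiodoalkene should tolerate these cold, non-aqueous conditions.

**Step 11**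
Reactants: 22 4-bromo-5-(diiodomethylidene)-3-[(1R)-1-hydroxybutyl]furan-2(5H)-one; 1 tributyltin hydride
Product: 23 (5E)-4-bromo-3-[(1R)-1-hydroxybutyl]-5-(iodomethylidene)furan-2(5H)-one
Conditions: Pd(PPh3)4 (5 mol %), Bu3SnH (1.0 equiv, slow addition), BHT (cat.), PhMe, 0 °C → rt, dark
Reagents that add atoms: none
Why: In this Pd-catalysed stereoselective hydrogenolysis of a 1,1-dihaloalkene, Pd(0) should insert into the more accessible C–I bond on the O1 side, away from the C4 bromine, and hydride transfer with reductive elimination under retention leaves the iodine cis to C4, the (5E)-alkene; C–I insertion should outpace C–Br insertion.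

**Compound list**
1 | tributyltin hydride | CCCC[SnH](CCCC)CCCC | starting material
2 | butanal | CCCC=O | starting material
3 | tributylstannyllithium | [Li][Sn](CCCC)(CCCC)CCCC | intermediate
4 | lithium 1-(tributylstannyl)butan-1-olate (racemic) | [Li+].CCCC([O-])[Sn](CCCC)(CCCC)CCCC | intermediate
5 | 1-(tributylstannyl)butan-1-one | CCCC(=O)[Sn](CCCC)(CCCC)CCCC | intermediate
6 | (1S)-1-(tributylstannyl)butan-1-ol | CCC[C@@H](O)[Sn](CCCC)(CCCC)CCCC | intermediate
7 | tributyl[(1S)-1-(methoxymethoxy)butyl]stannane | CCC[C@@H](OCOC)[Sn](CCCC)(CCCC)CCCC | intermediate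
8 | di-tert-butyl squarate (3,4-di-tert-butoxycyclobut-3-ene-1,2-dione) | CC(C)(C)OC1=C(OC(C)(C)C)C(=O)C1=O | starting material
9 | [(1S)-1-(methoxymethoxy)butyl]lithium | CCC[C@@H](OCOC)[Li] | intermediate
10 | lithium 2,3-di-tert-butoxy-1-[(1R)-1-(methoxymethoxy)butyl]-4-oxocyclobut-2-en-1-olate (both C1 epimers) | [Li+].CCC[C@@H](OCOC)C1([O-])C(OC(C)(C)C)=C(OC(C)(C)C)C1=O | intermediate
11 | 3-tert-butoxy-4-[(1R)-1-(methoxymethoxy)butyl]cyclobut-3-ene-1,2-dione | CCC[C@@H](OCOC)C1=C(OC(C)(C)C)C(=O)C1=O | intermediate
12 | (trimethylsilyl)methyllithium | [Li]C[Si](C)(C)C | starting material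
13 | 3-tert-butoxy-4-hydroxy-2-[(1R)-1-(methoxymethoxy)butyl]-4-[(trimethylsilyl)methyl]cyclobut-2-en-1-one (both C4 epimers) | CCC[C@@H](OCOC)C1=C(OC(C)(C)C)C(O)(C[Si](C)(C)C)C1=O | intermediate
14 | 4-tert-butoxy-3-[(1R)-1-(methoxymethoxy)butyl]-5-methylidenefuran-2(5H)-one | CCC[C@@H](OCOC)C1=C(OC(C)(C)C)C(=C)OC1=O | intermediate
15 | 4-hydroxy-3-[(1R)-1-(methoxymethoxy)butyl]-5-methylidenefuran-2(5H)-one | CCC[C@@H](OCOC)C1=C(O)C(=C)OC1=O | intermediate
16 | 4-bromo-3-[(1R)-1-(methoxymethoxy)butyl]-5-methylidenefuran-2(5H)-one | CCC[C@@H](OCOC)C1=C(Br)C(=C)OC1=O | intermediate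
17 | 4-bromo-5-chloro-5-(iodomethyl)-3-[(1R)-1-(methoxymethoxy)butyl]furan-2(5H)-one (both C5 epimers) | CCC[C@@H](OCOC)C1=C(Br)C(Cl)(CI)OC1=O | intermediate
18 | 4-bromo-5-(iodomethylidene)-3-[(1R)-1-(methoxymethoxy)butyl]furan-2(5H)-one (5E/5Z mixture) | CCC[C@@H](OCOC)C1=C(Br)C(=CI)OC1=O | intermediate
19 | 4-bromo-5-chloro-5-(diiodomethyl)-3-[(1R)-1-(methoxymethoxy)butyl]furan-2(5H)-one (both C5 epimers) | CCC[C@@H](OCOC)C1=C(Br)C(Cl)(C(I)I)OC1=O | intermediate
20 | 4-bromo-5-(diiodomethylidene)-3-[(1R)-1-(methoxymethoxy)butyl]furan-2(5H)-one | CCC[C@@H](OCOC)C1=C(Br)C(=C(I)I)OC1=O | intermediate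
21 | 4-bromo-3-[(1R)-1-(bromomethoxy)butyl]-5-(diiodomethylidene)furan-2(5H)-one | CCC[C@@H](OCBr)C1=C(Br)C(=C(I)I)OC1=O | intermediate
22 | 4-bromo-5-(diiodomethylidene)-3-[(1R)-1-hydroxybutyl]furan-2(5H)-one | CCC[C@@H](O)C1=C(Br)C(=C(I)I)OC1=O | intermediate
23 | (5E)-4-bromo-3-[(1R)-1-hydroxybutyl]-5-(iodomethylidene)furan-2(5H)-one | CCC[C@@H](O)C1=C(Br)/C(=C\I)OC1=O | target

**Step count**
Total steps: 11. Longest linear sequence: 11 steps (1 and 2 to 23).

**Steps most likely to fail**

1. Step 11 (site-selective hydrodeiodination). Oxidative addition may not distinguish the two C–I bonds well enough, may go on to the second iodine or enter the C4–Br bond, and a competing tin-radical chain would scramble the alkene geometry. The fallback gives up the diiodide. It sets out from 18: the geometric isomers are separated by chromatography with exclusion of light to give (5E)-4-bromo-5-(iodomethylidene)-3-[(1R)-1-(methoxymethoxy)butyl]furan-2(5H)-one F1. The (5Z)-isomer is returned to a photostationary E/Z mixture by direct irradiation, a known behaviour of 5-ylidene butenolides, and separated again. F1 is treated with Me2BBr at −78 °C, which should give (5E)-4-bromo-3-[(1R)-1-(bromomethoxy)butyl]-5-(iodomethylidene)furan-2(5H)-one F2; this is hydrolysed on bicarbonate work-up, and the route is rejoined at 23.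

2. Step 9 (second iodination). The iodoalkene of 18 may be too poor a nucleophile, or the β-iodo oxocarbenium intermediate may give up I+ again faster than it takes up chloride, so that the second iodine is not introduced. The fallback moves both iodinations to the more electron-rich tert-butyl tetronate. It sets out from 14: direct vinylic iodination with N-iodosuccinimide (MeCN, 0 °C, then Et3N) should give 4-tert-butoxy-5-(iodomethylidene)-3-[(1R)-1-(methoxymethoxy)butyl]furan-2(5H)-one F3 and, on repetition, 4-tert-butoxy-5-(diiodomethylidene)-3-[(1R)-1-(methoxymethoxy)butyl]furan-2(5H)-one F4. TFA then frees 5-(diiodomethylidene)-4-hydroxy-3-[(1R)-1-(methoxymethoxy)butyl]furan-2(5H)-one F5, and oxalyl bromide with catalytic DMF converts it into 20, where the route is rejoined.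

3. Step 6 (ring expansion). Acid-promoted Peterson elimination of the β-hydroxysilane before oxidation, or fragmentation toward the CH2SiMe3 group, could divert the alkoxy intermediate. The fallback uses a plain methyl group and a two-stage ending. It sets out from 11: methyllithium (THF, −78 °C) gives 3-tert-butoxy-4-hydroxy-2-[(1R)-1-(methoxymethoxy)butyl]-4-methylcyclobut-2-en-1-one F6. Lead tetraacetate in toluene then expands the ring with acetate capture of the cation, as is usual for carbinols carrying a simple alkyl group, to give 3-tert-butoxy-4-[(1R)-1-(methoxymethoxy)butyl]-2-methyl-5-oxo-2,5-dihydrofuran-2-yl acetate F7. Ionisation–deprotonation of this acylal (TMSOTf, Et3N, CH2Cl2, −78 °C) removes the acetate and gives 14, where the route is rejoined.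

**Further compounds**
F1 | step 11 | (5E)-4-bromo-5-(iodomethylidene)-3-[(1R)-1-(methoxymethoxy)butyl]furan-2(5H)-one | CCC[C@@H](OCOC)C1=C(Br)/C(=C\I)OC1=O
F2 | step 11 | (5E)-4-bromo-3-[(1R)-1-(bromomethoxy)butyl]-5-(iodomethylidene)furan-2(5H)-one | CCC[C@@H](OCBr)C1=C(Br)/C(=C\I)OC1=O
F3 | step 9 | 4-tert-butoxy-5-(iodomethylidene)-3-[(1R)-1-(methoxymethoxy)butyl]furan-2(5H)-one (5E/5Z mixture) | CCC[C@@H](OCOC)C1=C(OC(C)(C)C)C(=CI)OC1=O
F4 | step 9 | 4-tert-butoxy-5-(diiodomethylidene)-3-[(1R)-1-(methoxymethoxy)butyl]furan-2(5H)-one | CCC[C@@H](OCOC)C1=C(OC(C)(C)C)C(=C(I)I)OC1=O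
F5 | step 9 | 5-(diiodomethylidene)-4-hydroxy-3-[(1R)-1-(methoxymethoxy)butyl]furan-2(5H)-one | CCC[C@@H](OCOC)C1=C(O)C(=C(I)I)OC1=O
F6 | step 6 | 3-tert-butoxy-4-hydroxy-2-[(1R)-1-(methoxymethoxy)butyl]-4-methylcyclobut-2-en-1-one (both C4 epimers) | CCC[C@@H](OCOC)C1=C(OC(C)(C)C)C(C)(O)C1=O
F7 | step 6 | 3-tert-butoxy-4-[(1R)-1-(methoxymethoxy)butyl]-2-methyl-5-oxo-2,5-dihydrofuran-2-yl acetate (both C2 epimers) | CCC[C@@H](OCOC)C1=C(OC(C)(C)C)C(C)(OC(C)=O)OC1=O
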